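**Plan**

- The target is four (−)-epicatechin units joined 4β→8 (unit 1 on top, unit 4 at the bottom); units 1, 3 and 4 are taken from (−)-epicatechin and unit 2 is built de novo.
- Retrosynthetic cuts, in order: the benzyl ethers and one C8–Br cap; the top interflavan bond C4(unit 1)–C8(unit 2); ring C of unit 2 across O1–C2 and C3–C4; the bond from the future C4 of unit 2 to ring A of unit 2; the lower interflavan bond C4(unit 3)–C8(unit 4).
- Enabling feature: in unit 2, O1 is a phenol oxygen on C8a, and C4 is a doubly benzylic carbon on C4a that also carries C8 of unit 3. O=C8a–C4a=C4 is therefore a latent ortho-quinone methide and C2=C3 a latent Z-β-acyloxystyrene.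
- Forward order: the 8-bromo dimer of units 3–4 is made; it is lithiated and added to a phloroglucinol-type salicylaldehyde to give a benzhydrol; the ortho-quinone methide [4+2] closes ring C of unit 2; unit 1 is coupled at C8 of unit 2; deprotection follows.
- Stereochemistry: C2/C3 of units 1, 3 and 4 come from epicatechin; C4 of units 1 and 3 arises by attack anti to the 3-benzyloxy group; C2, C3 and C4 of unit 2 arise in the cycloaddition (Z-alkene gives 2,3-cis; endo addition to the Z-methide gives 3,4-trans; a chiral phosphoric acid sets the absolute sense).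

Key step: step 10

Assumption: TRIP is used as the enantiomer matched to the required face of the ortho-quinone methide; the sense of induction cannot be derived with certainty for a methide of this size.

Remark: flavan numbering (O1, C2, C3, C4, C4a, C5–C8, C8a; B ring primed) is used throughout; "4β" means trans to the C3 oxygen and trans to the C2 aryl group.

**Step 1**
Reactants: 1 (−)-epicatechin
Product: 2 5,7,3',4'-tetra-O-benzyl-(−)-epicatechin
Conditions: BnBr (4.4 equiv), K2CO3, DMF, 0 °C → rt, N2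
Reagents that add atoms: benzyl bromide, BrCc1ccccc1
Why: Williamson etherification of the four phenols with a carbonate base should leave the less acidic secondary 3-OH free, and the low temperature under nitrogen should avoid base-induced epimerization at C2; no new stereocentre.

**Step 2**
Reactants: 2 5,7,3',4'-tetra-O-benzyl-(−)-epicatechin
Product: 3 3,5,7,3',4'-penta-O-benzyl-(−)-epicatechin
Conditions: NaH, BnBr, n-Bu4NI (cat.), THF/DMF, 0 °C → rt
Reagents that add atoms: benzyl bromide, BrCc1ccccc1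
Why: Williamson etherification of the secondary alkoxide; the stereocentres are not touched.

**Step 3**
Reactants: 3 3,5,7,3',4'-penta-O-benzyl-(−)-epicatechin
Product: 4 4β-(2-ethoxyethoxy)-3,5,7,3',4'-penta-O-benzylepicatechin
Conditions: DDQ (2 equiv), 2-ethoxyethanol (5 equiv), CH2Cl2, rt
Reagents that add atoms: 2-ethoxyethanol, CCOCCO
Why: DDQ benzylic oxidation abstracts hydride from C4 (cation stabilized by the 5,7-dioxygenated ring A), and the alcohol should add anti to the 3-benzyloxy group to give the 4β ether.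

**Step 4**
Reactants: 4 4β-(2-ethoxyethoxy)-3,5,7,3',4'-penta-O-benzylepicatechin
Product: 5 8-bromo-4β-(2-ethoxyethoxy)-3,5,7,3',4'-penta-O-benzylepicatechin
Conditions: NBS (1.05 equiv), CH2Cl2, −78 → −20 °C, dark
Reagents that add atoms: N-bromosuccinimide, O=C1CCC(=O)N1Br
Why: electrophilic aromatic bromination should go to C8, the more accessible nucleophilic position of ring A (C6 lies between two benzyloxy groups); the bromine is a helper that blocks self-condensation and later serves as the lithiation handle.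

**Step 5**
Reactants: 5 8-bromo-4β-(2-ethoxyethoxy)-3,5,7,3',4'-penta-O-benzylepicatechin; 3 3,5,7,3',4'-penta-O-benzyl-(−)-epicatechin (1.5 equiv, excess recovered)
Product: 6 8-bromo-3,5,7,3',4'-penta-O-benzylepicatechin-(4β→8)-3,5,7,3',4'-penta-O-benzylepicatechin
Conditions: TMSOTf (cat.), CH2Cl2, −78 °C; then Et3N
Reagents that add atoms: none
Why: Lewis acid-promoted Friedel–Crafts-type interflavan coupling: TMSOTf ionizes the 4-alkoxy group and C8 of 3 should attack the C4 cation anti to the 3-benzyloxy group (4β, 3,4-trans), while the bromine cap stops the electrophile from coupling with itself.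

**Step 6**
Reactants: 7 3,5-bis(benzyloxy)phenol
Product: 8 2-hydroxy-4,6-bis(benzyloxy)benzaldehyde
Conditions: MgCl2, Et3N, (CH2O)n, MeCN, reflux; dilute HCl work-up
Reagents that add atoms: paraformaldehyde (formaldehyde), C=O
Why: magnesium phenoxide-directed ortho-formylation (Casnati–Skattebøl) delivers formaldehyde only ortho to the phenol oxygen and a second formaldehyde takes up hydride; the two ortho positions are equivalent.

**Step 7**
Reactants: 9 3,4-bis(benzyloxy)benzaldehyde
Product: 10 1,2-bis(benzyloxy)-4-ethynylbenzene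
Conditions: dimethyl (1-diazo-2-oxopropyl)phosphonate, K2CO3, MeOH/THF, rt
Reagents that add atoms: dimethyl (1-diazo-2-oxopropyl)phosphonate (Ohira–Bestmann reagent), CC(=O)C(=[N+]=[N-])P(=O)(OC)OC
Why: Seyferth–Gilbert homologation in the Ohira–Bestmann form converts the aldehyde into the terminal alkyne under conditions that leave benzyl ethers intact.

**Step 8**
Reactants: 10 1,2-bis(benzyloxy)-4-ethynylbenzene
Product: 11 (Z)-2-[3,4-bis(benzyloxy)phenyl]ethenyl benzoate
Conditions: PhCO2H (1.1 equiv), Ru(η3-CH2C(CH3)CH2)2(Ph2P(CH2)4PPh2) (2 mol %, divalent ruthenium), toluene, 50 °C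
Reagents that add atoms: benzoic acid, OC(=O)c1ccccc1
Why: ruthenium-catalysed anti-Markovnikov addition of a carboxylic acid to a terminal alkyne proceeds through a ruthenium vinylidene and should give the Z-enol ester, which fixes the later 2,3-cis relationship.

**Step 9**
Reactants: 6 8-bromo dimer; 8 2-hydroxy-4,6-bis(benzyloxy)benzaldehyde (2 equiv)
Product: 14 benzhydrol [2-hydroxy-4,6-bis(benzyloxy)phenyl](dimer-8-yl)methanol as a mixture of carbinol epimers, via aryllithium 12 (not isolated), via sodium phenoxide 13 (not isolated)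
Conditions: 6, n-BuLi (1.05 equiv), THF, −78 °C; separately 8, NaH (1.0 equiv), THF, 0 °C; phenoxide solution added at −78 °C, then → 0 °C; H2O (pH 7 buffer) quench
Reagents that add atoms: none
Why: bromine–lithium exchange at −78 °C should outrun deprotonation of benzylic ethers, and the aryllithium adds 1,2 to the formyl group of the pre-formed phenoxide (aryllithium addition to a salicylaldehyde salt); the new carbinol centre is formed without control and is erased in step 10.

**Step 10**
Reactants: 14 benzhydrol; 11 (Z)-2-[3,4-bis(benzyloxy)phenyl]ethenyl benzoate (3 equiv)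
Product: 16 3-O-benzoyl-5,7,3',4'-tetra-O-benzylepicatechin-(4β→8)-3,5,7,3',4'-penta-O-benzylepicatechin-(4β→8)-3,5,7,3',4'-penta-O-benzylepicatechin, via ortho-quinone methide 15 (not isolated)
Conditions: TRIP [3,3'-bis(2,4,6-triisopropylphenyl)-1,1'-binaphthyl-2,2'-diyl hydrogen phosphate] (10 mol %, the enantiomer that delivers 16), 5 Å molecular sieves, toluene (dilute in 14), 0 °C → rt
Reagents that add atoms: none
Why: Proposed new method: the phosphoric acid ionizes the doubly activated benzhydrol of 14 with loss of water and binds the resulting ortho-quinone methide 15 (O=C8a–C4a=C4 of the future unit 2) through its carbonyl oxygen, and the Z-enol benzoate 11 should add across O and C4 in an inverse-electron-demand hetero-Diels–Alder reaction that is concerted but asynchronous, the benzoate-bearing carbon bonding to C4 ahead of O1–C2 closure because the developing positive charge is best held at the benzylic carbon para to a benzyloxy group and not next to the weakly donating acyloxy group, which places the aryl group at C2 and the oxygen at C3. The closest known reaction type is the Brønsted acid-catalysed [4+2] cycloaddition of ortho-quinone methides from ortho-hydroxybenzhydrols with anethole-type styrenes to give 2,4-diarylchromans; new here are the enol ester as the two-carbon partner and the doubly trioxygenated diaryl methide. Ring C of unit 2 closes in the [4+2] mode, the C3–C4 and O1–C2 bonds forming in one event. C2 and C3 should come out cis because the Z geometry of 11 is transferred suprafacially; C4 should come out trans to C3 because the bulky aryl on the methide carbon turns toward the carbonyl oxygen to avoid the C5 benzyloxy group (Z methide, aryl inside) and the styrene adds endo; the absolute sense is set by the chiral phosphate pocket, and since units 3 and 4 are enantiopure the wrong-face adduct is a diastereomer that can be removed. The step needs chemoselective methide formation at the one free phenol (O5 and O7 are benzylated), regioselectivity from the stronger aryl donor, and a non-polar medium with a weak acid so that no free benzylic cation, which could rotate or be captured by the benzoate carbonyl, intervenes.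

**Step 11**
Reactants: 16 trimer benzoate
Product: 17 5,7,3',4'-tetra-O-benzylepicatechin-(4β→8)-3,5,7,3',4'-penta-O-benzylepicatechin-(4β→8)-3,5,7,3',4'-penta-O-benzylepicatechin (free 3-OH on the top unit)
Conditions: NaOMe (cat.), MeOH/THF, rt → 40 °C
Reagents that add atoms: none
Why: base-catalysed transesterification (Zemplén-type methanolysis) removes the benzoate helper, and benzyl ethers and interflavan bonds are stable to methoxide; no stereocentre is affected.

**Step 12**
Reactants: 17 trimer alcohol; 5 8-bromo-4β-(2-ethoxyethoxy)-3,5,7,3',4'-penta-O-benzylepicatechin (1.2 equiv)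
Product: 18 8-bromo-3,5,7,3',4'-penta-O-benzylepicatechin-(4β→8)-5,7,3',4'-tetra-O-benzylepicatechin-(4β→8)-3,5,7,3',4'-penta-O-benzylepicatechin-(4β→8)-3,5,7,3',4'-penta-O-benzylepicatechin
Conditions: TMSOTf (cat.), CH2Cl2, −78 °C; then Et3N
Reagents that add atoms: none
Why: the same Lewis acid-promoted interflavan coupling as in step 5: C8 of the top unit of 17, the only free C8 and the most nucleophilic aromatic position, should attack the C4 cation anti to the 3-benzyloxy group (4β), and the bromine cap prevents self-coupling of 5.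

**Step 13**
Reactants: 18 bromo tetramer
Product: 19 epicatechin-(4β→8)-epicatechin-(4β→8)-epicatechin-(4β→8)-epicatechin (target)
Conditions: H2 (1 atm), Pd(OH)2/C, Et3N (1.1 equiv), THF/MeOH/H2O, rt
Reagents that add atoms: none
Why: catalytic hydrogenolysis should cleave the nineteen benzyl ethers and the C8–Br bond in one operation, the amine taking up HBr so that the acid-labile interflavan bonds survive; no stereocentre is touched.

**Compound list**

1 | (−)-epicatechin | Oc1cc(O)c2c(c1)O[C@H](c1ccc(O)c(O)c1)[C@H](O)C2 | starting material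
2 | 5,7,3',4'-tetra-O-benzyl-(−)-epicatechin | C(c3ccccc3)Oc1cc(OCc3ccccc3)c2c(c1)O[C@H](c1ccc(OCc3ccccc3)c(OCc3ccccc3)c1)[C@H](O)C2 | intermediate
3 | 3,5,7,3',4'-penta-O-benzyl-(−)-epicatechin | C(c3ccccc3)Oc1cc(OCc3ccccc3)c2c(c1)O[C@H](c1ccc(OCc3ccccc3)c(OCc3ccccc3)c1)[C@H](OCc3ccccc3)C2 | intermediate
4 | 4β-(2-ethoxyethoxy)-3,5,7,3',4'-penta-O-benzylepicatechin | C(c3ccccc3)Oc1cc(OCc3ccccc3)c2c(c1)O[C@H](c1ccc(OCc3ccccc3)c(OCc3ccccc3)c1)[C@H](OCc3ccccc3)[C@H]2OCCOCC | intermediate
5 | 8-bromo-4β-(2-ethoxyethoxy)-3,5,7,3',4'-penta-O-benzylepicatechin | C(c3ccccc3)Oc1cc(OCc3ccccc3)c2c(c1Br)O[C@H](c1ccc(OCc3ccccc3)c(OCc3ccccc3)c1)[C@H](OCc3ccccc3)[C@H]2OCCOCC | intermediate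
6 | 8-bromo-3,5,7,3',4'-penta-O-benzylepicatechin-(4β→8)-3,5,7,3',4'-penta-O-benzylepicatechin | Brc1c(OCc3ccccc3)cc(OCc3ccccc3)c2c1O[C@H](c1ccc(OCc3ccccc3)c(OCc3ccccc3)c1)[C@H](OCc3ccccc3)[C@H]2c1c(OCc3ccccc3)cc(OCc3ccccc3)c2c1O[C@H](c1ccc(OCc3ccccc3)c(OCc3ccccc3)c1)[C@H](OCc3ccccc3)C2 | intermediate
7 | 3,5-bis(benzyloxy)phenol | Oc1cc(OCc2ccccc2)cc(OCc2ccccc2)c1 | starting material
8 | 2-hydroxy-4,6-bis(benzyloxy)benzaldehyde | O=Cc1c(O)cc(OCc2ccccc2)cc1OCc1ccccc1 | intermediate
9 | 3,4-bis(benzyloxy)benzaldehyde | O=Cc1ccc(OCc2ccccc2)c(OCc2ccccc2)c1 | starting material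
10 | 1,2-bis(benzyloxy)-4-ethynylbenzene | C#Cc1ccc(OCc2ccccc2)c(OCc2ccccc2)c1 | intermediate
11 | (Z)-2-[3,4-bis(benzyloxy)phenyl]ethenyl benzoate | c1ccccc1C(=O)O/C=C\c1ccc(OCc2ccccc2)c(OCc2ccccc2)c1 | intermediate
12 | 8-lithio derivative of dimer 6 (aryllithium) | [Li]c1c(OCc3ccccc3)cc(OCc3ccccc3)c2c1O[C@H](c1ccc(OCc3ccccc3)c(OCc3ccccc3)c1)[C@H](OCc3ccccc3)[C@H]2c1c(OCc3ccccc3)cc(OCc3ccccc3)c2c1O[C@H](c1ccc(OCc3ccccc3)c(OCc3ccccc3)c1)[C@H](OCc3ccccc3)C2 | intermediate
13 | sodium 3,5-bis(benzyloxy)-2-formylphenolate | [Na+].[O-]c1cc(OCc2ccccc2)cc(OCc2ccccc2)c1C=O | intermediate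
14 | benzhydrol: dimer 6 with the C8 bromine replaced by CH(OH)Ar, Ar = 2-hydroxy-4,6-bis(benzyloxy)phenyl; carbinol carbon as both epimers | Oc1cc(OCc3ccccc3)cc(OCc3ccccc3)c1C(O)c1c(OCc3ccccc3)cc(OCc3ccccc3)c2c1O[C@H](c1ccc(OCc3ccccc3)c(OCc3ccccc3)c1)[C@H](OCc3ccccc3)[C@H]2c1c(OCc3ccccc3)cc(OCc3ccccc3)c2c1O[C@H](c1ccc(OCc3ccccc3)c(OCc3ccccc3)c1)[C@H](OCc3ccccc3)C2 | intermediate
15 | ortho-quinone methide: 3,5-bis(benzyloxy)-6-(arylmethylidene)cyclohexa-2,4-dien-1-one, aryl = C8 of the units 3–4 dimer, Z (aryl syn to the carbonyl) | O=C1C=C(OCc3ccccc3)C=C(OCc3ccccc3)/C1=C/c1c(OCc3ccccc3)cc(OCc3ccccc3)c2c1O[C@H](c1ccc(OCc3ccccc3)c(OCc3ccccc3)c1)[C@H](OCc3ccccc3)[C@H]2c1c(OCc3ccccc3)cc(OCc3ccccc3)c2c1O[C@H](c1ccc(OCc3ccccc3)c(OCc3ccccc3)c1)[C@H](OCc3ccccc3)C2 | intermediate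
16 | 3-O-benzoyl-5,7,3',4'-tetra-O-benzylepicatechin-(4β→8)-3,5,7,3',4'-penta-O-benzylepicatechin-(4β→8)-3,5,7,3',4'-penta-O-benzylepicatechin | C(c3ccccc3)Oc1cc(OCc3ccccc3)c2c(c1)O[C@H](c1ccc(OCc3ccccc3)c(OCc3ccccc3)c1)[C@H](OC(=O)c3ccccc3)[C@H]2c1c(OCc3ccccc3)cc(OCc3ccccc3)c2c1O[C@H](c1ccc(OCc3ccccc3)c(OCc3ccccc3)c1)[C@H](OCc3ccccc3)[C@H]2c1c(OCc3ccccc3)cc(OCc3ccccc3)c2c1O[C@H](c1ccc(OCc3ccccc3)c(OCc3ccccc3)c1)[C@H](OCc3ccccc3)C2 | intermediate
17 | 5,7,3',4'-tetra-O-benzylepicatechin-(4β→8)-3,5,7,3',4'-penta-O-benzylepicatechin-(4β→8)-3,5,7,3',4'-penta-O-benzylepicatechin | C(c3ccccc3)Oc1cc(OCc3ccccc3)c2c(c1)O[C@H](c1ccc(OCc3ccccc3)c(OCc3ccccc3)c1)[C@H](O)[C@H]2c1c(OCc3ccccc3)cc(OCc3ccccc3)c2c1O[C@H](c1ccc(OCc3ccccc3)c(OCc3ccccc3)c1)[C@H](OCc3ccccc3)[C@H]2c1c(OCc3ccccc3)cc(OCc3ccccc3)c2c1O[C@H](c1ccc(OCc3ccccc3)c(OCc3ccccc3)c1)[C@H](OCc3ccccc3)C2 | intermediate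
18 | 8-bromo-3,5,7,3',4'-penta-O-benzylepicatechin-(4β→8)-5,7,3',4'-tetra-O-benzylepicatechin-(4β→8)-3,5,7,3',4'-penta-O-benzylepicatechin-(4β→8)-3,5,7,3',4'-penta-O-benzylepicatechin | Brc1c(OCc3ccccc3)cc(OCc3ccccc3)c2c1O[C@H](c1ccc(OCc3ccccc3)c(OCc3ccccc3)c1)[C@H](OCc3ccccc3)[C@H]2c1c(OCc3ccccc3)cc(OCc3ccccc3)c2c1O[C@H](c1ccc(OCc3ccccc3)c(OCc3ccccc3)c1)[C@H](O)[C@H]2c1c(OCc3ccccc3)cc(OCc3ccccc3)c2c1O[C@H](c1ccc(OCc3ccccc3)c(OCc3ccccc3)c1)[C@H](OCc3ccccc3)[C@H]2c1c(OCc3ccccc3)cc(OCc3ccccc3)c2c1O[C@H](c1ccc(OCc3ccccc3)c(OCc3ccccc3)c1)[C@H](OCc3ccccc3)C2 | intermediate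
19 | epicatechin-(4β→8)-epicatechin-(4β→8)-epicatechin-(4β→8)-epicatechin (the all-4β→8 procyanidin tetramer) | Oc1cc(O)c2c(c1)O[C@H](c1ccc(O)c(O)c1)[C@H](O)[C@H]2c1c(O)cc(O)c2c1O[C@H](c1ccc(O)c(O)c1)[C@H](O)[C@H]2c1c(O)cc(O)c2c1O[C@H](c1ccc(O)c(O)c1)[C@H](O)[C@H]2c1c(O)cc(O)c2c1O[C@H](c1ccc(O)c(O)c1)[C@H](O)C2 | target

**Step count and risks**

Total step count: 13. Longest linear sequence: 10 steps (steps 1, 2, 3, 4, 5, 9, 10, 11, 12, 13).

Steps most likely to fail:

1. Step 10 (proposed new method). The Z-enol benzoate may be too weak a partner for the strongly stabilized methide. The addition may turn stepwise, with rotation of a free benzylic cation or its capture by the benzoate carbonyl and loss of the 2,3-cis relationship. The endo and facial preferences may be low, and the methide may be consumed by Friedel–Crafts attack of other electron-rich rings. Fallback by known interflavan coupling, setting out from compound 4 (with 3 and 2) and coming back at compound 17: TMSOTf-promoted coupling of 4 with an excess of 3 in CH2Cl2 at −78 °C should give the bromine-free dimer 3,5,7,3',4'-penta-O-benzylepicatechin-(4β→8)-3,5,7,3',4'-penta-O-benzylepicatechin F1. DDQ and 2-ethoxyethanol on 2 should give 4β-(2-ethoxyethoxy)-5,7,3',4'-tetra-O-benzylepicatechin F2 with a free 3-OH. TMSOTf- or Yb(OTf)3-promoted coupling of F2 with an excess of F1, by attack of C8 of the upper unit of F1 anti to the C3 oxygen, should give 17.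

2. Step 9. The aryllithium may be quenched by proton transfer, may add sluggishly to the electron-rich phenoxide aldehyde, or the doubly activated benzhydrol may ionize during work-up and purification. Fallback through a protected phenol, setting out from compound 8 and coming back at compound 14: allyl bromide and K2CO3 in DMF should give 2-(allyloxy)-4,6-bis(benzyloxy)benzaldehyde F3. Addition of aryllithium 12 (from 6 and n-BuLi as before) to F3 should give the O-allyl benzhydrol F4. Pd(PPh3)4 (zerovalent palladium) with K2CO3 in MeOH should remove the allyl group under basic conditions and give 14.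

3. Step 12. The late coupling may suffer from attack at C6 positions, from acid-induced cleavage or scrambling of the existing interflavan bonds, or from O-alkylation of the free 3-OH. Fallback through a thioether donor under neutral thiophilic activation, setting out from compound 5 and coming back at compound 18: exchange of the 4-alkoxy group with 2-mercaptobenzothiazole and AlMe3 should give 8-bromo-4β-(1,3-benzothiazol-2-ylsulfanyl)-3,5,7,3',4'-penta-O-benzylepicatechin F5. AgBF4 in THF at 0 °C should then couple F5 with 17 at C8 of its top unit and give 18.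

**Further compounds**

F1 | step 10 | 3,5,7,3',4'-penta-O-benzylepicatechin-(4β→8)-3,5,7,3',4'-penta-O-benzylepicatechin | C(c3ccccc3)Oc1cc(OCc3ccccc3)c2c(c1)O[C@H](c1ccc(OCc3ccccc3)c(OCc3ccccc3)c1)[C@H](OCc3ccccc3)[C@H]2c1c(OCc3ccccc3)cc(OCc3ccccc3)c2c1O[C@H](c1ccc(OCc3ccccc3)c(OCc3ccccc3)c1)[C@H](OCc3ccccc3)C2
F2 | step 10 | 4β-(2-ethoxyethoxy)-5,7,3',4'-tetra-O-benzylepicatechin (free 3-OH) | C(c3ccccc3)Oc1cc(OCc3ccccc3)c2c(c1)O[C@H](c1ccc(OCc3ccccc3)c(OCc3ccccc3)c1)[C@H](O)[C@H]2OCCOCC
F3 | step 9 | 2-(allyloxy)-4,6-bis(benzyloxy)benzaldehyde | O=Cc1c(OCC=C)cc(OCc2ccccc2)cc1OCc1ccccc1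
F4 | step 9 | O-allyl benzhydrol: benzhydrol 14 with the phenol as its allyl ether | C=CCOc1cc(OCc3ccccc3)cc(OCc3ccccc3)c1C(O)c1c(OCc3ccccc3)cc(OCc3ccccc3)c2c1O[C@H](c1ccc(OCc3ccccc3)c(OCc3ccccc3)c1)[C@H](OCc3ccccc3)[C@H]2c1c(OCc3ccccc3)cc(OCc3ccccc3)c2c1O[C@H](c1ccc(OCc3ccccc3)c(OCc3ccccc3)c1)[C@H](OCc3ccccc3)C2
F5 | step 12 | 8-bromo-4β-(1,3-benzothiazol-2-ylsulfanyl)-3,5,7,3',4'-penta-O-benzylepicatechin | C(c3ccccc3)Oc1cc(OCc3ccccc3)c2c(c1Br)O[C@H](c1ccc(OCc3ccccc3)c(OCc3ccccc3)c1)[C@H](OCc3ccccc3)[C@H]2Sc1nc3ccccc3s1
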